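**Strategy**

Ring B of the target, its quaternary C4 with both methyls, and C20 are already present in (1S,5S)-verbenone (labdane numbering): the enone β-carbon is C10, the carbonyl C8, one bridgehead C5, and the gem-dimethyl bridge C4, tied to C7 by a strained cyclobutane bond. A single TiCl4 cascade adds allyltrimethylsilane to C10 (C1–C10), traps the enolate with the side-chain aldehyde (C9–C11), then breaks the C4–C7 bond; the freed C4 cation is captured by the allyl terminus (C3–C4), closing ring A as the trans-decalin. The precursor is therefore just verbenone, the silane and aldehyde 3; ketone-to-allylic-acetate adjustment at C8 finishes the route.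

Key step: step 2

Assumption: compounds 1, 4 and 5 are taken as commercial. Atoms in the text carry labdane numbers (ring A: C1–C5 and C10; ring B: C5–C10; C17 on C8; C20 on C10; side chain C11–C16). Centres that are erased later (C2 in 8–11; C9 and C11 in 8 and 9; the alkene geometry in 10) are left undefined in the SMILES on purpose.

**Route**

Step 1
Reactants: 1 (R)-5-methoxy-3-methyl-5-oxopentanoic acid
Product: 3 methyl (R)-3-methyl-5-oxopentanoate, via acid chloride 2 (not isolated)
Conditions: (COCl)2, DMF (cat.), CH2Cl2, 0 → 20 °C; then LiAlH(OtBu)3, THF, −78 °C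
Reagents that add atoms: none
Why: Acyl chloride formation followed by partial hydride reduction of the acid chloride with the bulky alkoxyaluminium hydride should stop at the aldehyde and spare the methyl ester at −78 °C; the stereocentre is β to both carbonyls and is not touched.

Step 2
Reactants: 4 (1S,5S)-verbenone; 5 allyltrimethylsilane; 3 methyl (R)-3-methyl-5-oxopentanoate
Product: 8 methyl (3R)-5-[(4aR,8aR)-7-chloro-5,5,8a-trimethyl-2-oxodecahydronaphthalen-1-yl]-5-hydroxy-3-methylpentanoate, via titanium enolate 6 (not isolated), via titanium aldolate 7 (not isolated)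
Conditions: TiCl4 (3 equiv in all), CH2Cl2, −78 °C, 4 then 5 (1.05 equiv); then 3, −78 °C; warm to 20 °C; aq. NaHCO3
Reagents that add atoms: titanium tetrachloride, Cl[Ti](Cl)(Cl)Cl
Why: Proposed new method: TiCl4 activates enone 4 and allylsilane 5 adds to C10 from the face opposite the gem-dimethyl bridge (Hosomi–Sakurai conjugate allylation), which forms C1–C10 and fixes C10, and titanium enolate 6 is then trapped by aldehyde 3 (the known allylation–aldol three-component variant), which forms C9–C11 and returns the C8 carbonyl as chelate 7. On warming, the Lewis-acid-bound ketone induces heterolysis of the strained C7–C4 cyclobutane bond, the closest precedent being the SnCl4-promoted ring opening of 4-substituted nopinones, to give a C7=C8 titanium enolate and a tertiary cation at C4. Ring A then closes by 6-endo-trig attack of the terminal allyl carbon C3 on this cation (Markovnikov cation–olefin cyclisation, forming C3–C4), and chloride quenches the secondary cation at C2. The ring fusion can only be trans, because C5 is inherited from 4 and the allyl group entered anti to the C4 bridge, so C1 and C4 are trans on ring B; C2, C9 and C11 form as mixtures that steps 3 to 5 remove. The step needs 1,4- over 1,2-allylation (secured by the β,β-disubstituted enone under TiCl4), cleavage of C7–C4 and not C5–C4 (C10 is already quaternary when the ketone is regenerated, so only the bond α to the carbonyl can ionise), and C–C capture of the cation (chloride or oxygen adducts of a tertiary cation re-ionise under TiCl4, the carbocyclisation does not). Each event is precedented separately; only their merger in one flask is new.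

Step 3
Reactants: 8 methyl (3R)-5-[(4aR,8aR)-7-chloro-5,5,8a-trimethyl-2-oxodecahydronaphthalen-1-yl]-5-hydroxy-3-methylpentanoate
Product: 10 methyl (3R)-5-[(4aR,8aR)-7-chloro-5,5,8a-trimethyl-2-oxooctahydronaphthalen-1(2H)-ylidene]-3-methylpentanoate, via mesylate 9 (not isolated)
Conditions: MsCl, Et3N, CH2Cl2, 0 °C; then DBU, 20 °C
Reagents that add atoms: none
Why: Mesylation of the aldol and E1cB elimination through the C9 enolate (aldol dehydration) should give the exocyclic enone and erase the C9 and C11 centres; the secondary chloride is inert to DBU at 20 °C.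

Step 4
Reactants: 10 methyl (3R)-5-[(4aR,8aR)-7-chloro-5,5,8a-trimethyl-2-oxooctahydronaphthalen-1(2H)-ylidene]-3-methylpentanoate
Product: 11 methyl (3R)-5-[(1S,4aR,8aR)-7-chloro-5,5,8a-trimethyl-2-oxodecahydronaphthalen-1-yl]-3-methylpentanoate
Conditions: H2 (1 atm), Pd/C, EtOAc, 20 °C
Reagents that add atoms: none
Why: Heterogeneous catalytic hydrogenation should deliver hydrogen to the exocyclic enone C=C from the face opposite the axial C10 methyl, so H-9 ends trans to that methyl and the side chain equatorial (9S); ketone, ester and C–Cl stay intact.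

Step 5
Reactants: 11 methyl (3R)-5-[(1S,4aR,8aR)-7-chloro-5,5,8a-trimethyl-2-oxodecahydronaphthalen-1-yl]-3-methylpentanoate
Product: 12 methyl (3R)-3-methyl-5-[(1S,4aR,8aR)-5,5,8a-trimethyl-2-oxodecahydronaphthalen-1-yl]pentanoate
Conditions: Bu3SnH, AIBN (cat.), toluene, 110 °C
Reagents that add atoms: none
Why: Radical chain dehalogenation with tributyltin hydride removes the secondary chloride, so both C2 epimers converge on one ketone without touching C9.

Step 6
Reactants: 12 methyl (3R)-3-methyl-5-[(1S,4aR,8aR)-5,5,8a-trimethyl-2-oxodecahydronaphthalen-1-yl]pentanoate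
Product: 13 methyl (3R)-3-methyl-5-[(1S,4aR,8aR)-5,5,8a-trimethyl-2-{[(trifluoromethyl)sulfonyl]oxy}-1,4,4a,5,6,7,8,8a-octahydronaphthalen-1-yl]pentanoate
Conditions: KN(SiMe3)2 (1.05 equiv), THF, −78 °C; then PhNTf2, −78 → 0 °C
Reagents that add atoms: N-phenyl-bis(trifluoromethanesulfonimide), O=S(=O)(N(c1ccccc1)S(=O)(=O)C(F)(F)F)C(F)(F)F
Why: Kinetic enolisation by the hindered amide should occur at the C7 methylene and not at the tertiary C9–H beside the quaternary C10, and O-triflation (enol triflate formation) then fixes the C7=C8 position without epimerising C9; the ketone is more acidic than the ester.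

Step 7
Reactants: 13 methyl (3R)-3-methyl-5-[(1S,4aR,8aR)-5,5,8a-trimethyl-2-{[(trifluoromethyl)sulfonyl]oxy}-1,4,4a,5,6,7,8,8a-octahydronaphthalen-1-yl]pentanoate
Product: 14 methyl (3R)-5-[(1S,4aR,8aR)-2-(hydroxymethyl)-5,5,8a-trimethyl-1,4,4a,5,6,7,8,8a-octahydronaphthalen-1-yl]-3-methylpentanoate
Conditions: Bu3SnCH2OH, Pd(PPh3)4 (cat.), LiCl, 1,4-dioxane, 100 °C
Reagents that add atoms: (tributylstannyl)methanol, CCCC[Sn](CCCC)(CCCC)CO
Why: Migita–Kosugi–Stille coupling of the alkenyl triflate with the hydroxymethylstannane should install C17 as CH2OH with the alkene held at C7=C8; the methyl ester is inert.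

Step 8
Reactants: 14 methyl (3R)-5-[(1S,4aR,8aR)-2-(hydroxymethyl)-5,5,8a-trimethyl-1,4,4a,5,6,7,8,8a-octahydronaphthalen-1-yl]-3-methylpentanoate
Product: 15 methyl (3R)-5-[(1S,4aR,8aR)-2-(acetoxymethyl)-5,5,8a-trimethyl-1,4,4a,5,6,7,8,8a-octahydronaphthalen-1-yl]-3-methylpentanoate
Conditions: Ac2O, pyridine, DMAP (cat.), CH2Cl2, 20 °C
Reagents that add atoms: acetic anhydride, CC(=O)OC(C)=O
Why: DMAP-catalysed acylation of the primary allylic alcohol should give the acetate without affecting the ester or any stereocentre.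

**Compound list**

1 | (R)-5-methoxy-3-methyl-5-oxopentanoic acid (monomethyl (R)-3-methylglutarate) | COC(=O)C[C@H](C)CC(=O)O | starting material
2 | methyl (S)-5-chloro-3-methyl-5-oxopentanoate (acid chloride) | COC(=O)C[C@H](C)CC(=O)Cl | intermediate
3 | methyl (R)-3-methyl-5-oxopentanoate | COC(=O)C[C@H](C)CC=O | intermediate
4 | (1S,5S)-verbenone, (1S,5S)-4,6,6-trimethylbicyclo[3.1.1]hept-3-en-2-one | CC1=CC(=O)[C@H]2C[C@@H]1C2(C)C | starting material
5 | allyltrimethylsilane | C=CC[Si](C)(C)C | starting material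
6 | trichloro{[(1S,4R,5R)-4-allyl-4,6,6-trimethylbicyclo[3.1.1]hept-2-en-2-yl]oxy}titanium (titanium enolate, allyl anti to the gem-dimethyl bridge) | C=CC[C@@]1(C)C=C(O[Ti](Cl)(Cl)Cl)[C@H]2C[C@@H]1C2(C)C | intermediate
7 | methyl (3R)-5-[(1S,4R,5R)-4-allyl-4,6,6-trimethyl-2-oxobicyclo[3.1.1]heptan-3-yl]-3-methyl-5-[(trichlorotitanio)oxy]pentanoate (titanium aldolate; ring C3 and carbinol centre as mixtures) | C=CC[C@@]1(C)C(C(O[Ti](Cl)(Cl)Cl)C[C@@H](C)CC(=O)OC)C(=O)[C@H]2C[C@@H]1C2(C)C | intermediate
8 | methyl (3R)-5-[(4aR,8aR)-7-chloro-5,5,8a-trimethyl-2-oxodecahydronaphthalen-1-yl]-5-hydroxy-3-methylpentanoate (trans-fused; mixture at ring C1, ring C7 and the carbinol carbon) | COC(=O)C[C@H](C)CC(O)C1C(=O)CC[C@@H]2C(C)(C)CC(Cl)C[C@@]12C | intermediate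
9 | methyl (3R)-5-[(4aR,8aR)-7-chloro-5,5,8a-trimethyl-2-oxodecahydronaphthalen-1-yl]-3-methyl-5-[(methylsulfonyl)oxy]pentanoate | COC(=O)C[C@H](C)CC(OS(C)(=O)=O)C1C(=O)CC[C@@H]2C(C)(C)CC(Cl)C[C@@]12C | intermediate
10 | methyl (3R)-5-[(4aR,8aR)-7-chloro-5,5,8a-trimethyl-2-oxooctahydronaphthalen-1(2H)-ylidene]-3-methylpentanoate (alkene isomers, ring C7 epimers) | COC(=O)C[C@H](C)CC=C1C(=O)CC[C@@H]2C(C)(C)CC(Cl)C[C@@]12C | intermediate
11 | methyl (3R)-5-[(1S,4aR,8aR)-7-chloro-5,5,8a-trimethyl-2-oxodecahydronaphthalen-1-yl]-3-methylpentanoate (ring C7 epimers) | COC(=O)C[C@H](C)CC[C@@H]1C(=O)CC[C@@H]2C(C)(C)CC(Cl)C[C@@]12C | intermediate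
12 | methyl (3R)-3-methyl-5-[(1S,4aR,8aR)-5,5,8a-trimethyl-2-oxodecahydronaphthalen-1-yl]pentanoate | COC(=O)C[C@H](C)CC[C@@H]1C(=O)CC[C@@H]2C(C)(C)CCC[C@@]12C | intermediate
13 | methyl (3R)-3-methyl-5-[(1S,4aR,8aR)-5,5,8a-trimethyl-2-{[(trifluoromethyl)sulfonyl]oxy}-1,4,4a,5,6,7,8,8a-octahydronaphthalen-1-yl]pentanoate | COC(=O)C[C@H](C)CC[C@@H]1C(OS(=O)(=O)C(F)(F)F)=CC[C@@H]2C(C)(C)CCC[C@@]12C | intermediate
14 | methyl (3R)-5-[(1S,4aR,8aR)-2-(hydroxymethyl)-5,5,8a-trimethyl-1,4,4a,5,6,7,8,8a-octahydronaphthalen-1-yl]-3-methylpentanoate | COC(=O)C[C@H](C)CC[C@@H]1C(CO)=CC[C@@H]2C(C)(C)CCC[C@@]12C | intermediate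
15 | methyl (3R)-5-[(1S,4aR,8aR)-2-(acetoxymethyl)-5,5,8a-trimethyl-1,4,4a,5,6,7,8,8a-octahydronaphthalen-1-yl]-3-methylpentanoate (CNP0149025.1) | COC(=O)C[C@H](C)CC[C@@H]1C(COC(C)=O)=CC[C@@H]2C(C)(C)CCC[C@@]12C | target

**Step count and risks**

Total step count: 8. Longest linear sequence: 8 steps (1 → 3 → 8 → 10 → 11 → 12 → 13 → 14 → 15); 7 steps from verbenone 4.

Steps most likely to fail:

Step 2. The verbenone cyclobutane may open under the Lewis acid before the allyl group has been delivered, or the tertiary cation may be lost by proton loss or capture by the aldolate oxygen faster than ring closure. Fallback with known chemistry, the three events separated: setting out from 4, copper-catalysed conjugate addition of allylmagnesium bromide in the presence of Me3SiCl (CuBr·SMe2 cat., THF, −78 °C) should give the silyl enol ether [(1S,4R,5R)-4-allyl-4,6,6-trimethylbicyclo[3.1.1]hept-2-en-2-yl]oxy(trimethyl)silane F1. A Mukaiyama aldol addition of F1 to 3 (BF3·OEt2, CH2Cl2, −78 °C) should give the bicyclic aldol methyl (3R)-5-[(1S,4R,5R)-4-allyl-4,6,6-trimethyl-2-oxobicyclo[3.1.1]heptan-3-yl]-5-hydroxy-3-methylpentanoate F2. SnCl4 (CH2Cl2, 0 → 20 °C), the reagent known to open 4-substituted nopinones, should then cleave the cyclobutane and close ring A, and the route is rejoined at 8.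

Step 7. Transfer of the hydroxymethyl group from tin to the hindered alkenylpalladium may be slow, so that reduction or hydrolysis of the triflate takes over. Fallback: setting out from 13, palladium-catalysed reductive carbonylation (Pd(PPh3)4, CO 1 atm, Bu3SnH, THF, 50 °C) should give the enal methyl (3R)-5-[(1S,4aR,8aR)-2-formyl-5,5,8a-trimethyl-1,4,4a,5,6,7,8,8a-octahydronaphthalen-1-yl]-3-methylpentanoate F3. Luche reduction (NaBH4, CeCl3·7H2O, MeOH, 0 °C) reduces the aldehyde beside the ester and rejoins the route at 14.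

Step 4. Hydrogen delivery at the hindered exocyclic enone beside the quaternary C10 may stall or show poor facial selectivity, giving the C9 epimer. Fallback: setting out from 10, conjugate hydride reduction with [(Ph3P)CuH]6 (toluene, 20 °C) followed by kinetic protonation of the enolate from the face opposite the C10 methyl should give the same ketone and rejoin the route at 11; no new compound is made.

Further compounds

F1 | step 2 | [(1S,4R,5R)-4-allyl-4,6,6-trimethylbicyclo[3.1.1]hept-2-en-2-yl]oxy(trimethyl)silane | C=CC[C@@]1(C)C=C(O[Si](C)(C)C)[C@H]2C[C@@H]1C2(C)C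
F2 | step 2 | methyl (3R)-5-[(1S,4R,5R)-4-allyl-4,6,6-trimethyl-2-oxobicyclo[3.1.1]heptan-3-yl]-5-hydroxy-3-methylpentanoate | C=CC[C@@]1(C)C(C(O)C[C@@H](C)CC(=O)OC)C(=O)[C@H]2C[C@@H]1C2(C)C
F3 | step 7 | methyl (3R)-5-[(1S,4aR,8aR)-2-formyl-5,5,8a-trimethyl-1,4,4a,5,6,7,8,8a-octahydronaphthalen-1-yl]-3-methylpentanoate | COC(=O)C[C@H](C)CC[C@@H]1C(C=O)=CC[C@@H]2C(C)(C)CCC[C@@]12C
F0 | step 4 | none | none
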